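How does the opening rate of Q + G → Z over J go with Q and with G, and what share of Q does Friday's flask reach by 5.9 h?

| setting | Thursday's | Monday's | Sunday's | Tuesday's | Friday's |
|---|---|---|---|---|---|
| Q | 0.300 M | 0.150 M | 0.450 M | 0.300 M | 0.620 M |
| G | 0.240 M | 0.0900 M | 0.240 M | 0.240 M | 0.240 M |
| J | 0.00600 M | 0.00600 M | 0.00600 M | 0.00600 M | 0.00600 M |
| Z |  |  |  | 0.0900 M |  |
| time |  |  |  |  | 5.9 h |

| run | time / h | [Z] / M |
|---|---|---|
| Thursday's run | 1.2 | 0.1153 |
| Thursday's run | 2.4 | 0.1427 |
| Thursday's run | 3.5 | 0.1560 |
| Thursday's run | 4.7 | 0.1611 |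
| Thursday's run | 5.9 | 0.1650 |
| Monday's run | 1.2 | 0.0302 |
| Monday's run | 2.4 | 0.0430 |
| Monday's run | 3.5 | 0.0469 |
| Monday's run | 4.7 | 0.0509 |
| Monday's run | 5.9 | 0.0510 |
| Sunday's run | 1.2 | 0.1491 |
| Sunday's run | 2.4 | 0.1781 |
| Sunday's run | 3.5 | 0.1893 |
| Sunday's run | 4.7 | 0.1942 |
| Sunday's run | 5.9 | 0.1979 |
| Tuesday's run | 1.2 | 0.2036 |
| Tuesday's run | 2.4 | 0.2345 |
| Tuesday's run | 3.5 | 0.2455 |
| Tuesday's run | 4.7 | 0.2510 |
| Tuesday's run | 5.9 | 0.2531 |

(standard deviation of a reading: 9 × 10⁻⁴ M)

1. how the opening rate goes with [G] round the charge of the Thursday's run: the exponent of the rate at two percent of Q gone to Z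
2. how the opening rate goes with [Q] round the charge of the Thursday's run: the exponent of the rate at two percent of Q gone to Z (one fixed amount of Z, the same in the runs compared)
3. Z in the Friday's run at 5.9 h, as a share of the Q charged

- Overall: Q + G -> Z, with J as catalyst.
- Constant volume, constant temperature.
- "The second partner" is G.
- An order is taken over about fifteen percent of the charge, up and down.

Thursday's readings flatten with 0.0750 M of G, the limiting reagent of that charge, still unreacted. Tuesday's flask, charged with Z, makes 0.163 M by 5.9 h against Thursday's 0.1650 M. The forecast and I therefore both read the stall as a loss during the run, not as a return from Z. We part on what the loss means for the opening rate.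

We share one measure, the dose: the logarithm of the ratio of Q left to G left, taken relative to the same ratio at the charge, and then divided by the excess of Q charged over G charged, with each unit of Z taking one of each. It is the rate constant times catalyst summed over time, if the rate is first order in both. At 5.9 h it reads 6.08 M⁻¹ on Thursday, 7.01 M⁻¹ on Monday, whose G charge differs as well, and 5.53 M⁻¹ on Sunday, so from Thursday to Sunday, at one G charge, it falls as Q charged rises.

The forecast takes this fall as a property of the rate law: “This suggests mild saturation, with Q order about 0.9 and G order about 1.” It gives 0.88 for Q, 1 for G and 35.1% for Friday, from a dose of about 5.1.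

I read the fall as something that builds up with time. Sunday's dose against Thursday's gives an apparent Q order of 0.892 at 1.2 h but 0.767 at 5.9 h. An order belonging to the rate law should read about the same at both times, and this reading sinks between them, so I commit to an opening order of 1 in Q. For Friday I run the dose on from Thursday's along the logarithm of Q charged, with the slope from Monday to Sunday in spite of Monday's other G charge, which gives 5.10 M⁻¹ and a share of 35.1%. That is the forecast's figure, from the same measure, so it is no separate check.

The simulation gives 1.0 for Q, 1.0 for G and 34.7% for Friday.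

    J + Q + G → Z + J (540.0 M⁻² h⁻¹)
    Q → Yx (0.2750 h⁻¹)
    J + Q → Zu + Q (1.022 M⁻¹ h⁻¹)

Where two percent of Thursday's Q has turned, Sunday's rate over Thursday's is 1.51, and the ratio of their Q charges is 1.50. The forecast's 0.88 lies close to the 0.892 read over the span up to 1.2 h, not to the opening order. Friday's share corresponds to a dose of 4.84 M⁻¹, which is less than the 5.10 M⁻¹ run on beforehand and 0.796 of Thursday's 6.08 M⁻¹.

The readings are calculated on assumed constants, noise included.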